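## Retrosynthetic overview

1. Cut the C11=C12 double bond (carotenoid numbering) by a Wittig reaction: target ⇐ bicyclic C15 (Z)-enal 20 + C12 phosphonium salt 26, the latter from 2,7-dimethylocta-2,4,6-trienedial 21.
2. The dihydrofuran ring (formed last) ⇐ gold-catalysed 5-endo cyclisation of α-hydroxyallene 17, which transfers the allene axis into the C8 stereocentre.
3. Allene ⇐ syn-SN2' hydride opening of alkynyl epoxide 14; 14 ⇐ Sonogashira coupling of ethynyl epoxide 11 with (Z)-iodoenoate 13, which fixes the Z double bond next to the ring.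
4. Oxirane (temporary ring, formed first) ⇐ Sharpless epoxidation of allylic alcohol 8, which sets C5; 8 ⇐ enol triflate carbonylation of silylated actinol.
5. The cyclohexane ring is present from the start: ketoisophorone 1 → (R)-levodione 2 (ene-reductase) → actinol 3 (ketoreductase), which sets C3.

Assumption: the SMILES is read literally, i.e. (3S,5R,8S) in carotenoid numbering [(2S,6S,7aR) in benzofuran numbering], the double bond next to the ring Z and all others E; compounds 1, 12, 21 and 22 are taken as commercial.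

## Route

Step 1
Reactants: 1 2,6,6-trimethylcyclohex-2-ene-1,4-dione (ketoisophorone)
Product: 2 (6R)-2,2,6-trimethylcyclohexane-1,4-dione
Conditions: ene-reductase (Old Yellow Enzyme family), NADH (cat.), formate dehydrogenase, HCO2Na, KH2PO4/K2HPO4 buffer pH 7.0, 30 °C
Reagents that add atoms: none
Why: Biocatalytic asymmetric conjugate reduction, in which the flavin-dependent ene-reductase adds hydride and a proton trans across the enedione C=C bond and so sets the methyl-bearing centre as R.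

Step 2
Reactants: 2 (6R)-2,2,6-trimethylcyclohexane-1,4-dione
Product: 3 (4R,6R)-4-hydroxy-2,2,6-trimethylcyclohexan-1-one (actinol)
Conditions: ketoreductase (NADH-dependent carbonyl reductase of the levodione reductase type), NADH (cat.), formate dehydrogenase, HCO2Na, KH2PO4/K2HPO4 buffer pH 7.0, 30 °C
Reagents that add atoms: none
Why: Enzymatic ketone reduction that touches only the unhindered C4 carbonyl and sets the carbinol centre as R (trans to the methyl group) under enzyme control; this centre becomes C3 of the target.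

Step 3
Reactants: 3 (4R,6R)-4-hydroxy-2,2,6-trimethylcyclohexan-1-one
Product: 4 (4R,6R)-4-(tert-butyldimethylsilyloxy)-2,2,6-trimethylcyclohexan-1-one
Conditions: TBSCl, imidazole, DMF, rt
Reagents that add atoms: tert-butyldimethylsilyl chloride (CC(C)(C)[Si](C)(C)Cl)
Why: Standard silyl ether protection of the secondary alcohol, with no change at the stereocentres.

Step 4
Reactants: 4 (4R,6R)-4-(tert-butyldimethylsilyloxy)-2,2,6-trimethylcyclohexan-1-one
Product: 6 (4R)-4-(tert-butyldimethylsilyloxy)-2,6,6-trimethylcyclohex-1-en-1-yl trifluoromethanesulfonate, via lithium enolate 5 (not isolated)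
Conditions: LiN(iPr)2, THF, −78 °C; then PhNTf2, −78 °C → rt
Reagents that add atoms: N-phenylbis(trifluoromethanesulfonimide) (FC(F)(F)S(=O)(=O)N(c1ccccc1)S(=O)(=O)C(F)(F)F)
Why: Enol triflate formation is regiodefined because only the methine α-carbon carries a proton (the other α-carbon is quaternary); the methyl-bearing centre becomes sp2 and the carbinol centre is untouched.

Step 5
Reactants: 6 (4R)-4-(tert-butyldimethylsilyloxy)-2,6,6-trimethylcyclohex-1-en-1-yl trifluoromethanesulfonate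
Product: 7 methyl (4R)-4-(tert-butyldimethylsilyloxy)-2,6,6-trimethylcyclohex-1-ene-1-carboxylate
Conditions: Pd(OAc)2 (5 mol %), PPh3 (10 mol %), CO (1 atm), MeOH, Et3N, DMF, 60 °C
Reagents that add atoms: carbon monoxide ([C-]#[O+]); methanol (CO)
Why: Palladium-catalysed alkoxycarbonylation, i.e. oxidative addition of zerovalent palladium into the vinyl triflate, CO insertion and methanolysis of the acyl palladium species.

Step 6
Reactants: 7 methyl (4R)-4-(tert-butyldimethylsilyloxy)-2,6,6-trimethylcyclohex-1-ene-1-carboxylate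
Product: 8 [(4R)-4-(tert-butyldimethylsilyloxy)-2,6,6-trimethylcyclohex-1-en-1-yl]methanol
Conditions: iBu2AlH, CH2Cl2, −78 → 0 °C; aq. KNaC4H4O6
Reagents that add atoms: none
Why: 1,2-Reduction of the unsaturated ester with the aluminium hydride gives the allylic alcohol needed for directed epoxidation.

Step 7
Reactants: 8 [(4R)-4-(tert-butyldimethylsilyloxy)-2,6,6-trimethylcyclohex-1-en-1-yl]methanol
Product: 9 [(1R,4S,6R)-4-(tert-butyldimethylsilyloxy)-2,2,6-trimethyl-7-oxabicyclo[4.1.0]heptan-1-yl]methanol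
Conditions: Ti(OiPr)4 (20 mol %), D-(−)-diethyl tartrate (24 mol %), tBuOOH, 4 Å MS, CH2Cl2, −20 °C
Reagents that add atoms: tert-butyl hydroperoxide (CC(C)(C)OO)
Why: Sharpless asymmetric epoxidation, in which the titanium D-(−)-tartrate catalyst delivers oxygen to the alkene face anti to the silyloxy group (reagent control) and sets both epoxide carbons, including the later C5 (R).

Step 8
Reactants: 9 [(1R,4S,6R)-4-(tert-butyldimethylsilyloxy)-2,2,6-trimethyl-7-oxabicyclo[4.1.0]heptan-1-yl]methanol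
Product: 10 (1S,4S,6R)-4-(tert-butyldimethylsilyloxy)-2,2,6-trimethyl-7-oxabicyclo[4.1.0]heptane-1-carbaldehyde
Conditions: (nPr4N)RuO4 (5 mol %), N-methylmorpholine N-oxide, 4 Å MS, CH2Cl2, rt
Reagents that add atoms: none
Why: Ley–Griffith oxidation is neutral and gives an epoxy aldehyde that cannot epimerise because its α-carbon is quaternary.

Step 9
Reactants: 10 (1S,4S,6R)-4-(tert-butyldimethylsilyloxy)-2,2,6-trimethyl-7-oxabicyclo[4.1.0]heptane-1-carbaldehyde
Product: 11 (1R,4S,6R)-4-(tert-butyldimethylsilyloxy)-1-ethynyl-2,2,6-trimethyl-7-oxabicyclo[4.1.0]heptane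
Conditions: dimethyl (1-diazo-2-oxopropyl)phosphonate, K2CO3, MeOH, 0 °C → rt
Reagents that add atoms: dimethyl (1-diazo-2-oxopropyl)phosphonate (COP(=O)(OC)C(=[N+]=[N-])C(C)=O)
Why: Seyferth–Gilbert homologation in the Ohira–Bestmann variant turns the non-enolisable aldehyde into the terminal alkyne under mild base that leaves the epoxide and silyl ether alone.

Step 10
Reactants: 12 ethyl but-2-ynoate
Product: 13 ethyl (2Z)-3-iodobut-2-enoate
Conditions: NaI, AcOH, 110 °C
Reagents that add atoms: sodium iodide ([Na+].[I-])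
Why: Conjugate hydroiodination of the ynoate proceeds by anti addition and gives the Z-iodoenoate (iodine cis to the ester).

Step 11
Reactants: 11 (1R,4S,6R)-4-(tert-butyldimethylsilyloxy)-1-ethynyl-2,2,6-trimethyl-7-oxabicyclo[4.1.0]heptane; 13 ethyl (2Z)-3-iodobut-2-enoate
Product: 14 ethyl (2Z)-5-[(1R,4S,6R)-4-(tert-butyldimethylsilyloxy)-2,2,6-trimethyl-7-oxabicyclo[4.1.0]heptan-1-yl]-3-methylpent-2-en-4-ynoate
Conditions: Pd(PPh3)4 (5 mol %), CuI (10 mol %), iPr2NH, THF, rt
Reagents that add atoms: none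
Why: Sonogashira coupling joins the terminal alkyne to the vinyl iodide with retention of the Z geometry, which is the Z double bond next to the ring in the target.

Step 12
Reactants: 14 ethyl (2Z)-5-[(1R,4S,6R)-4-(tert-butyldimethylsilyloxy)-2,2,6-trimethyl-7-oxabicyclo[4.1.0]heptan-1-yl]-3-methylpent-2-en-4-ynoate
Product: 16 (1R,5S)-5-(tert-butyldimethylsilyloxy)-2-[(3Z)-5-hydroxy-3-methylpenta-1,3-dien-1-ylidene]-1,3,3-trimethylcyclohexan-1-ol (allene axis R), via epoxy enynol aluminium alkoxide 15 (not isolated)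
Conditions: iBu2AlH (5 equiv), CH2Cl2, −78 → 0 °C; aq. KNaC4H4O6
Reagents that add atoms: none
Why: After ester reduction, aluminium hydride bound to the epoxide oxygen delivers hydride to the distal alkyne carbon on the face of the breaking C–O bond (syn-SN2' reduction of a propargylic epoxide), which sets the allene axis as R while the tertiary carbinol keeps its R configuration.

Step 13
Reactants: 16 (1R,5S)-5-(tert-butyldimethylsilyloxy)-2-[(3Z)-5-hydroxy-3-methylpenta-1,3-dien-1-ylidene]-1,3,3-trimethylcyclohexan-1-ol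
Product: 17 (1R,5S)-5-(tert-butyldimethylsilyloxy)-2-[(3Z)-5-(tert-butyldimethylsilyloxy)-3-methylpenta-1,3-dien-1-ylidene]-1,3,3-trimethylcyclohexan-1-ol (allene axis R)
Conditions: TBSCl (1.1 equiv), imidazole, CH2Cl2, 0 °C
Reagents that add atoms: tert-butyldimethylsilyl chloride (CC(C)(C)[Si](C)(C)Cl)
Why: Selective silylation of the primary alcohol (the tertiary one does not react) removes the only other nucleophile that could add to the allene in the next step.

Step 14
Reactants: 17 (1R,5S)-5-(tert-butyldimethylsilyloxy)-2-[(3Z)-5-(tert-butyldimethylsilyloxy)-3-methylpenta-1,3-dien-1-ylidene]-1,3,3-trimethylcyclohexan-1-ol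
Product: 18 (2S,6S,7aR)-6-(tert-butyldimethylsilyloxy)-2-[(2Z)-4-(tert-butyldimethylsilyloxy)but-2-en-2-yl]-4,4,7a-trimethyl-2,4,5,6,7,7a-hexahydro-1-benzofuran
Conditions: AuCl3 (2 mol %), THF, rt, dark
Reagents that add atoms: none
Why: Gold-catalysed 5-endo cycloisomerisation of the α-hydroxyallene, in which the tertiary hydroxyl adds to the gold-activated terminal allene carbon in the plane of the carbinol, so the R axis is transferred to the new 2S centre (C8 of the target) with the side chain cis to the angular methyl group.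

Step 15
Reactants: 18 (2S,6S,7aR)-6-(tert-butyldimethylsilyloxy)-2-[(2Z)-4-(tert-butyldimethylsilyloxy)but-2-en-2-yl]-4,4,7a-trimethyl-2,4,5,6,7,7a-hexahydro-1-benzofuran
Product: 19 (2S,6S,7aR)-2-[(2Z)-4-hydroxybut-2-en-2-yl]-4,4,7a-trimethyl-2,4,5,6,7,7a-hexahydro-1-benzofuran-6-ol
Conditions: Bu4NF, THF, rt
Reagents that add atoms: none
Why: Fluoride desilylation removes both silyl ethers under non-acidic conditions, which protects the acid-labile allylic ether centre.

Step 16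
Reactants: 19 (2S,6S,7aR)-2-[(2Z)-4-hydroxybut-2-en-2-yl]-4,4,7a-trimethyl-2,4,5,6,7,7a-hexahydro-1-benzofuran-6-ol
Product: 20 (2Z)-3-[(2S,6S,7aR)-6-hydroxy-4,4,7a-trimethyl-2,4,5,6,7,7a-hexahydro-1-benzofuran-2-yl]but-2-enal
Conditions: MnO2 (activated, excess), CH2Cl2, rt, dark
Reagents that add atoms: none
Why: Chemoselective allylic oxidation with MnO2 converts only the primary allylic alcohol, leaving the secondary ring alcohol and the Z geometry intact.

Step 17
Reactants: 21 (2E,4E,6E)-2,7-dimethylocta-2,4,6-trienedial; 22 ethyl (triphenylphosphoranylidene)acetate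
Product: 23 ethyl (2E,4E,6E,8E)-4,9-dimethyl-10-oxodeca-2,4,6,8-tetraenoate
Conditions: CH2Cl2, rt (21 in 2.5-fold excess, recovered)
Reagents that add atoms: none
Why: Wittig mono-olefination with a stabilised ylide is E-selective, and the excess of dialdehyde suppresses the double adduct.

Step 18
Reactants: 23 ethyl (2E,4E,6E,8E)-4,9-dimethyl-10-oxodeca-2,4,6,8-tetraenoate
Product: 24 ethyl (2E,4E,6E,8E)-10-hydroxy-4,9-dimethyldeca-2,4,6,8-tetraenoate
Conditions: NaBH4, EtOH/THF, −20 °C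
Reagents that add atoms: none
Why: Chemoselective 1,2-reduction of the conjugated aldehyde by borohydride leaves the ester untouched.

Step 19
Reactants: 24 ethyl (2E,4E,6E,8E)-10-hydroxy-4,9-dimethyldeca-2,4,6,8-tetraenoate
Product: 26 [(2E,4E,6E,8E)-10-ethoxy-2,7-dimethyl-10-oxodeca-2,4,6,8-tetraen-1-yl]triphenylphosphonium bromide, via allylic bromide 25 (not isolated)
Conditions: PBr3, pyridine (cat.), Et2O, −10 °C; then PPh3, EtOAc, rt
Reagents that add atoms: phosphorus tribromide (BrP(Br)Br); triphenylphosphine (c1ccc(cc1)P(c1ccccc1)c1ccccc1)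
Why: Allylic bromination followed by SN2 quaternisation of triphenylphosphine at the primary terminus gives the crystalline phosphonium salt without touching the polyene geometry.

Step 20
Reactants: 20 (2Z)-3-[(2S,6S,7aR)-6-hydroxy-4,4,7a-trimethyl-2,4,5,6,7,7a-hexahydro-1-benzofuran-2-yl]but-2-enal; 26 [(2E,4E,6E,8E)-10-ethoxy-2,7-dimethyl-10-oxodeca-2,4,6,8-tetraen-1-yl]triphenylphosphonium bromide
Product: 28 ethyl (2E,4E,6E,8E,10E,12Z)-13-[(2S,6S,7aR)-6-hydroxy-4,4,7a-trimethyl-2,4,5,6,7,7a-hexahydro-1-benzofuran-2-yl]-4,9-dimethyltetradeca-2,4,6,8,10,12-hexaenoate, via phosphonium ylide 27 (not isolated)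
Conditions: NaN(SiMe3)2 (0.95 equiv per 26), THF, −78 °C; then 20, −78 °C → rt
Reagents that add atoms: none
Why: Wittig olefination with an ylide stabilised by conjugation to the ester gives mainly the E double bond (minor Z isomer removed by chromatography), and because no free base remains the Z-enal geometry and the stereocentres are not touched.

Step 21
Reactants: 28 ethyl (2E,4E,6E,8E,10E,12Z)-13-[(2S,6S,7aR)-6-hydroxy-4,4,7a-trimethyl-2,4,5,6,7,7a-hexahydro-1-benzofuran-2-yl]-4,9-dimethyltetradeca-2,4,6,8,10,12-hexaenoate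
Product: 29 (2E,4E,6E,8E,10E,12Z)-13-[(2S,6S,7aR)-6-hydroxy-4,4,7a-trimethyl-2,4,5,6,7,7a-hexahydro-1-benzofuran-2-yl]-4,9-dimethyltetradeca-2,4,6,8,10,12-hexaen-1-ol (CNP0263491.3)
Conditions: iBu2AlH (4 equiv), THF, −78 °C; aq. KNaC4H4O6
Reagents that add atoms: none
Why: 1,2-Reduction of the polyenoate to the primary allylic alcohol under non-acidic work-up leaves the acid-labile C8 centre and all double bonds unchanged.

## Compound list

1 | 2,6,6-trimethylcyclohex-2-ene-1,4-dione (ketoisophorone) | CC1=CC(=O)CC(C)(C)C1=O | starting material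
2 | (6R)-2,2,6-trimethylcyclohexane-1,4-dione | O=C1C(C)(C)CC(=O)C[C@H]1C | intermediate
3 | (4R,6R)-4-hydroxy-2,2,6-trimethylcyclohexan-1-one | O=C1C(C)(C)C[C@H](O)C[C@H]1C | intermediate
4 | (4R,6R)-4-(tert-butyldimethylsilyloxy)-2,2,6-trimethylcyclohexan-1-one | O=C1C(C)(C)C[C@H](O[Si](C)(C)C(C)(C)C)C[C@H]1C | intermediate
5 | lithium (4R)-4-(tert-butyldimethylsilyloxy)-2,6,6-trimethylcyclohex-1-en-1-olate | CC1=C([O-])C(C)(C)C[C@H](O[Si](C)(C)C(C)(C)C)C1.[Li+] | intermediate
6 | (4R)-4-(tert-butyldimethylsilyloxy)-2,6,6-trimethylcyclohex-1-en-1-yl trifluoromethanesulfonate | CC1=C(OS(=O)(=O)C(F)(F)F)C(C)(C)C[C@H](O[Si](C)(C)C(C)(C)C)C1 | intermediate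
7 | methyl (4R)-4-(tert-butyldimethylsilyloxy)-2,6,6-trimethylcyclohex-1-ene-1-carboxylate | CC1=C(C(=O)OC)C(C)(C)C[C@H](O[Si](C)(C)C(C)(C)C)C1 | intermediate
8 | [(4R)-4-(tert-butyldimethylsilyloxy)-2,6,6-trimethylcyclohex-1-en-1-yl]methanol | CC1=C(CO)C(C)(C)C[C@H](O[Si](C)(C)C(C)(C)C)C1 | intermediate
9 | [(1R,4S,6R)-4-(tert-butyldimethylsilyloxy)-2,2,6-trimethyl-7-oxabicyclo[4.1.0]heptan-1-yl]methanol | OC[C@]12C(C)(C)C[C@H](O[Si](C)(C)C(C)(C)C)C[C@@]1(C)O2 | intermediate
10 | (1S,4S,6R)-4-(tert-butyldimethylsilyloxy)-2,2,6-trimethyl-7-oxabicyclo[4.1.0]heptane-1-carbaldehyde | O=C[C@]12C(C)(C)C[C@H](O[Si](C)(C)C(C)(C)C)C[C@@]1(C)O2 | intermediate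
11 | (1R,4S,6R)-4-(tert-butyldimethylsilyloxy)-1-ethynyl-2,2,6-trimethyl-7-oxabicyclo[4.1.0]heptane | C#C[C@]12C(C)(C)C[C@H](O[Si](C)(C)C(C)(C)C)C[C@@]1(C)O2 | intermediate
12 | ethyl but-2-ynoate | CC#CC(=O)OCC | starting material
13 | ethyl (2Z)-3-iodobut-2-enoate | CCOC(=O)/C=C(/C)I | intermediate
14 | ethyl (2Z)-5-[(1R,4S,6R)-4-(tert-butyldimethylsilyloxy)-2,2,6-trimethyl-7-oxabicyclo[4.1.0]heptan-1-yl]-3-methylpent-2-en-4-ynoate | CCOC(=O)/C=C(/C)C#C[C@]12C(C)(C)C[C@H](O[Si](C)(C)C(C)(C)C)C[C@@]1(C)O2 | intermediate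
15 | (2Z)-5-[(1R,4S,6R)-4-(tert-butyldimethylsilyloxy)-2,2,6-trimethyl-7-oxabicyclo[4.1.0]heptan-1-yl]-3-methylpent-2-en-4-yn-1-ol (present as its aluminium alkoxide; drawn as the alcohol) | OC/C=C(/C)C#C[C@]12C(C)(C)C[C@H](O[Si](C)(C)C(C)(C)C)C[C@@]1(C)O2 | intermediate
16 | (1R,5S)-5-(tert-butyldimethylsilyloxy)-2-[(3Z)-5-hydroxy-3-methylpenta-1,3-dien-1-ylidene]-1,3,3-trimethylcyclohexan-1-ol, allene axis R | OC/C=C(/C)C([H])=[C@@]=C1C(C)(C)C[C@H](O[Si](C)(C)C(C)(C)C)C[C@@]1(C)O | intermediate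
17 | (1R,5S)-5-(tert-butyldimethylsilyloxy)-2-[(3Z)-5-(tert-butyldimethylsilyloxy)-3-methylpenta-1,3-dien-1-ylidene]-1,3,3-trimethylcyclohexan-1-ol, allene axis R | CC(C)(C)[Si](C)(C)OC/C=C(/C)C([H])=[C@@]=C1C(C)(C)C[C@H](O[Si](C)(C)C(C)(C)C)C[C@@]1(C)O | intermediate
18 | (2S,6S,7aR)-6-(tert-butyldimethylsilyloxy)-2-[(2Z)-4-(tert-butyldimethylsilyloxy)but-2-en-2-yl]-4,4,7a-trimethyl-2,4,5,6,7,7a-hexahydro-1-benzofuran | CC(C)(C)[Si](C)(C)OC/C=C(/C)[C@@H]1C=C2C(C)(C)C[C@H](O[Si](C)(C)C(C)(C)C)C[C@@]2(C)O1 | intermediate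
19 | (2S,6S,7aR)-2-[(2Z)-4-hydroxybut-2-en-2-yl]-4,4,7a-trimethyl-2,4,5,6,7,7a-hexahydro-1-benzofuran-6-ol | OC/C=C(/C)[C@@H]1C=C2C(C)(C)C[C@H](O)C[C@@]2(C)O1 | intermediate
20 | (2Z)-3-[(2S,6S,7aR)-6-hydroxy-4,4,7a-trimethyl-2,4,5,6,7,7a-hexahydro-1-benzofuran-2-yl]but-2-enal | O=C/C=C(/C)[C@@H]1C=C2C(C)(C)C[C@H](O)C[C@@]2(C)O1 | intermediate
21 | (2E,4E,6E)-2,7-dimethylocta-2,4,6-trienedial | O=C/C(C)=C/C=C/C=C(C)/C=O | starting material
22 | ethyl (triphenylphosphoranylidene)acetate | CCOC(=O)C=P(c1ccccc1)(c1ccccc1)c1ccccc1 | starting material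
23 | ethyl (2E,4E,6E,8E)-4,9-dimethyl-10-oxodeca-2,4,6,8-tetraenoate | CCOC(=O)/C=C/C(C)=C/C=C/C=C(C)/C=O | intermediate
24 | ethyl (2E,4E,6E,8E)-10-hydroxy-4,9-dimethyldeca-2,4,6,8-tetraenoate | CCOC(=O)/C=C/C(C)=C/C=C/C=C(C)/CO | intermediate
25 | ethyl (2E,4E,6E,8E)-10-bromo-4,9-dimethyldeca-2,4,6,8-tetraenoate | CCOC(=O)/C=C/C(C)=C/C=C/C=C(C)/CBr | intermediate
26 | [(2E,4E,6E,8E)-10-ethoxy-2,7-dimethyl-10-oxodeca-2,4,6,8-tetraen-1-yl]triphenylphosphonium bromide | CCOC(=O)/C=C/C(C)=C/C=C/C=C(C)/C[P+](c1ccccc1)(c1ccccc1)c1ccccc1.[Br-] | intermediate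
27 | ethyl (2E,4E,6E,8E)-4,9-dimethyl-10-(triphenylphosphoranylidene)deca-2,4,6,8-tetraenoate | CCOC(=O)/C=C/C(C)=C/C=C/C=C(C)/C=P(c1ccccc1)(c1ccccc1)c1ccccc1 | intermediate
28 | ethyl (2E,4E,6E,8E,10E,12Z)-13-[(2S,6S,7aR)-6-hydroxy-4,4,7a-trimethyl-2,4,5,6,7,7a-hexahydro-1-benzofuran-2-yl]-4,9-dimethyltetradeca-2,4,6,8,10,12-hexaenoate | CCOC(=O)/C=C/C(C)=C/C=C/C=C(C)/C=C/C=C(/C)[C@@H]1C=C2C(C)(C)C[C@H](O)C[C@@]2(C)O1 | intermediate
29 | (2E,4E,6E,8E,10E,12Z)-13-[(2S,6S,7aR)-6-hydroxy-4,4,7a-trimethyl-2,4,5,6,7,7a-hexahydro-1-benzofuran-2-yl]-4,9-dimethyltetradeca-2,4,6,8,10,12-hexaen-1-ol | C/C(=C/C=C/C(C)=C/C=C/C=C(C)/C=C/CO)[C@@H]1C=C2C(C)(C)C[C@H](O)C[C@@]2(C)O1 | target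

## Step count and risks

Total step count: 21. Longest linear sequence: 17 steps (steps 1–9, 11–16, 20 and 21, from 1 to 29).

The three steps most likely to fail:

Step 12 (ester reduction with syn-SN2' opening to the allene). The risk is incomplete facial control in the hydride delivery, which would give an allene axis mixture and later C8 epimers. The fallback leaves the allene out and makes the dihydrofuran by the acid-induced epoxide-to-furanoid rearrangement; it sets out from 10 and comes back at 19. Aldehyde 10 is condensed in a Horner–Wadsworth–Emmons reaction (nBuLi, THF, −78 °C) with ethyl (2Z)-4-(diethoxyphosphoryl)-3-methylbut-2-enoate to give ethyl (2Z,4E)-5-[(1S,4S,6R)-4-(tert-butyldimethylsilyloxy)-2,2,6-trimethyl-7-oxabicyclo[4.1.0]heptan-1-yl]-3-methylpenta-2,4-dienoate F1, with the 2E isomer removed by chromatography. Reduction with iBu2AlH gives (2Z,4E)-5-[(1S,4S,6R)-4-(tert-butyldimethylsilyloxy)-2,2,6-trimethyl-7-oxabicyclo[4.1.0]heptan-1-yl]-3-methylpenta-2,4-dien-1-ol F2. A trace of pyridinium p-toluenesulfonate in CH2Cl2 at 0 °C then opens the epoxide at the allylic carbon and closes the furanoid ring to (2Z)-3-[(2S,6S,7aR)-6-(tert-butyldimethylsilyloxy)-4,4,7a-trimethyl-2,4,5,6,7,7a-hexahydro-1-benzofuran-2-yl]but-2-en-1-ol F3, which is separated from its 2R epimer by HPLC (the unwanted epimer is re-equilibrated under the same acid). Bu4NF gives 19.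

Step 14 (gold-catalysed cycloisomerisation). The risk is partial loss of the axis-to-centre transfer through a gold-stabilised dienyl cation, or side reactions of the vinylallene. The fallback replaces π-acid catalysis by a stoichiometric halocyclisation followed by dehalogenation; it sets out from 17 and comes back at 18. N-Iodosuccinimide in CH2Cl2 at −20 °C induces anti iodoetherification of the allene to (2R,6S,7aR)-6-(tert-butyldimethylsilyloxy)-2-[(2Z)-4-(tert-butyldimethylsilyloxy)but-2-en-2-yl]-3-iodo-4,4,7a-trimethyl-2,4,5,6,7,7a-hexahydro-1-benzofuran F4 (same spatial arrangement as in 18; the descriptor changes only because of the iodine). Reduction of the vinyl iodide with Bu3SnH and Pd(PPh3)4 (cat.) in THF gives 18.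

Step 20 (Wittig coupling). The risk is poor E selectivity at the new double bond or sluggish reaction of the strongly delocalised ylide. The fallback changes to a sulfone-based olefination (Julia–Kocienski); it sets out from 24 and comes back at 28. A Mitsunobu reaction of 24 with 2-mercaptobenzothiazole (PPh3, diisopropyl azodicarboxylate, THF) gives ethyl (2E,4E,6E,8E)-10-(1,3-benzothiazol-2-ylsulfanyl)-4,9-dimethyldeca-2,4,6,8-tetraenoate F5. Oxidation with H2O2 and (NH4)6Mo7O24 (cat.) in EtOH gives ethyl (2E,4E,6E,8E)-10-(1,3-benzothiazol-2-ylsulfonyl)-4,9-dimethyldeca-2,4,6,8-tetraenoate F6. Its anion (NaN(SiMe3)2, THF, −78 °C) adds to aldehyde 20 and collapses by Smiles rearrangement and elimination to 28.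

## Further compounds

F1 | step 12 | ethyl (2Z,4E)-5-[(1S,4S,6R)-4-(tert-butyldimethylsilyloxy)-2,2,6-trimethyl-7-oxabicyclo[4.1.0]heptan-1-yl]-3-methylpenta-2,4-dienoate | CCOC(=O)/C=C(/C)\C=C\[C@]12C(C)(C)C[C@H](O[Si](C)(C)C(C)(C)C)C[C@@]1(C)O2
F2 | step 12 | (2Z,4E)-5-[(1S,4S,6R)-4-(tert-butyldimethylsilyloxy)-2,2,6-trimethyl-7-oxabicyclo[4.1.0]heptan-1-yl]-3-methylpenta-2,4-dien-1-ol | OC/C=C(/C)\C=C\[C@]12C(C)(C)C[C@H](O[Si](C)(C)C(C)(C)C)C[C@@]1(C)O2
F3 | step 12 | (2Z)-3-[(2S,6S,7aR)-6-(tert-butyldimethylsilyloxy)-4,4,7a-trimethyl-2,4,5,6,7,7a-hexahydro-1-benzofuran-2-yl]but-2-en-1-ol | OC/C=C(/C)[C@@H]1C=C2C(C)(C)C[C@H](O[Si](C)(C)C(C)(C)C)C[C@@]2(C)O1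
F4 | step 14 | (2R,6S,7aR)-6-(tert-butyldimethylsilyloxy)-2-[(2Z)-4-(tert-butyldimethylsilyloxy)but-2-en-2-yl]-3-iodo-4,4,7a-trimethyl-2,4,5,6,7,7a-hexahydro-1-benzofuran | CC(C)(C)[Si](C)(C)OC/C=C(/C)[C@@H]1C(I)=C2C(C)(C)C[C@H](O[Si](C)(C)C(C)(C)C)C[C@@]2(C)O1
F5 | step 20 | ethyl (2E,4E,6E,8E)-10-(1,3-benzothiazol-2-ylsulfanyl)-4,9-dimethyldeca-2,4,6,8-tetraenoate | CCOC(=O)/C=C/C(C)=C/C=C/C=C(C)/CSc1nc2ccccc2s1
F6 | step 20 | ethyl (2E,4E,6E,8E)-10-(1,3-benzothiazol-2-ylsulfonyl)-4,9-dimethyldeca-2,4,6,8-tetraenoate | CCOC(=O)/C=C/C(C)=C/C=C/C=C(C)/CS(=O)(=O)c1nc2ccccc2s1
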